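(All runs were computed with constants of no real substance, and the scatter is random.)

At early times, up to 6.00 h, the south flask, the one asked about, showed no reading above 0.4%, against a scatter of 0.3 percentage points.

| flask | left-handed substrate | right-handed substrate | solid reagent | racemization catalyst | added ligand | remark | time |
|---|---|---|---|---|---|---|---|
| south | 0.10 M | 0.10 M | 0.25 M | 0.50 mM | 1 mM | the very flask that is asked about, followed so far |  |
| south-east | 0.067 M | 0.067 M | 0.25 M | 0.50 mM | 1 mM | run made earlier |  |
| flask | 0.10 M | 0.10 M | 0.250 M | 0.50 mM | 1.0 mM |  | 50 h |

| run | time / h | left-handed product / % | right-handed product / % |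
|---|---|---|---|
| south | 1.33 | 0.2 | 0 |
| south | 2.00 | 0 | 0.3 |
| south | 3.00 | 0 | 0 |
| south | 4.00 | 0 | 0.4 |
| south | 6.00 | 0 | 0.1 |
| south | 10.0 | 0.1 | 0 |
| south | 15.0 | 1.1 | 0.5 |
| south-east | 2.00 | 0 | 0.1 |
| south-east | 5.00 | 0.2 | 0 |
| south-east | 10.0 | 0 | 0.7 |
| south-east | 15.0 | 0.9 | 0.2 |
| south-east | 20.0 | 1.7 | 0.1 |
| south-east | 30.0 | 2.9 | 1.7 |
| south-east | 40.0 | 4.2 | 2.1 |

(scatter of a reading: 0.3 percentage points)

- partner is single-handed; left-handed substrate and right-handed substrate are mirror images of each other, charged as a racemate, each of them at the stated concentration
- solid, in amounts per volume of the solution: solid reagent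
- what was read earlier has a scatter of 0.3 percentage points, one standard deviation
- at the start none of the solid reagent is in solution
- an excess is the difference of the two amounts in percent of their sum
- an excess is below zero if the other one leads
- the handed part of partner does not stay in what it makes, so the products of the two hands are mirror images too

- excess of left-handed product over right-handed product in the product at 1.0 h
- excess of left-handed product over right-handed product in the product at 50 h
- part of the left-handed substrate and right-handed substrate charged together that has reacted at 50 h

I laid out the times as a ladder. On the first rung, 1.0 h, the south flask had no reading, its nearest being 0.2% of left-handed product at 1.33 h, so I inferred its excess. On the next rung product became readable. From the latest south-east reading I took the selectivity factor s, the amount of left-handed product over right-handed product: 2.00 at 40.0 h, a reading with a scatter of 0.3 points on 2.1%.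

Assuming that s holds while the substrate stays near racemic, the early end gives an excess of (s − 1)/(s + 1), or 33.3%, however little partner has formed.

The last rung is my estimate of the time to use the charge at the pace of the last south-east interval, 588 h. That is far longer than the 50 h asked about, so I kept the same excess at the late end. At 15.0 h the south flask had 1.60% of product and the south-east run 1.10%, a gap of 0.5 points against a scatter of 0.3 points on each of the four readings, so I let the south flask follow the south-east pace, which gave my estimate of 8.00% reacted at 50 h.

The forecast said an excess of 40% early, 36% late and 11% reacted, calling its early value “an uncertain extrapolation of the same selectivity”. Its early excess and its conversion stood higher than mine.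

The south flask gave an excess of 33.3% early, 32.8% late and 7.46% reacted, so the early excess lay 6.7 points under the forecast.

    partner + left-handed substrate → left-handed product (k = 9.60 × 10⁻⁵ L mol⁻¹ s⁻¹)
    partner + right-handed substrate → right-handed product (k = 4.80 × 10⁻⁵ L mol⁻¹ s⁻¹)
    left-handed substrate + racemization catalyst ⇌ right-handed substrate + racemization catalyst, rate k3*[racemization catalyst]*[left-handed substrate] forward; the back reaction follows from the equilibrium constant (k = 0.0340 L mol⁻¹ s⁻¹)
    racemization catalyst + added ligand ⇌ idle complex, settled at all times (K = 1300 L mol⁻¹)
    solid reagent ⇌ partner, rate k5*(cs5 - [partner]) while solid is left; crystals form when [partner] > cs5 (solubility = 34.0 mM, k = 4.60 × 10⁻⁶ s⁻¹)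

At 23.4 h in the south flask, the reaction with partner used left-handed substrate at 0.074 of the rate of the forward racemization step alone, slower than that step. With s, the share s/(s + 1) of the reacted charge makes 4.97% left-handed product in this flask, where 4.95% stood. The neighbour flask with 0.42 M of solid reagent reacted 7.46%, so s makes 4.97% there, and it held 4.95%.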